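## Retrosynthetic overview

1. The strategy rests on the single benzene ring (C1 bears the ester, C2 and C3 bear OH, C4–C6 are CH). Its non-aromatic tautomer, the cyclohex-5-ene-2,3-dione with the ester on C1, has the same formula, so the arene is traced back to that enedione and, two oxidations earlier, to cyclohexenediol 12.
2. The ring alkene C5=C6 is opened by ring-closing metathesis to the acyclic octa-1,7-diene 10, whose sp3 carbons C1–C4 already bear the ester, OH, OTBS and H2.
3. Diene 10 is cut at C1–C2 by an α-selective aldol. The dienolate of tetracosyl crotonate 3 supplies C1, C6 and the ester, and 2-silyloxypent-4-enal 7 supplies C2–C5.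
4. Only one ring is made. It is closed in step 5 and aromatised in step 7.

Key step: step 5

Assumption: ethyl 2-hydroxypent-4-enoate is bought as the racemate, and because the target has no stereocentre, every sp3 centre made on the way is carried as a mixture of racemic diastereomers.

## Route

Step 1
Reactants: 1 1-tetracosanol; 2 (E)-but-2-enoyl chloride (crotonyl chloride)
Product: 3 tetracosyl (E)-but-2-enoate (tetracosyl crotonate)
Conditions: 2 (1.3 equiv), pyridine (1.6 equiv), toluene, 50 °C
Reagents that add atoms: none
Why: Acylation of a primary alcohol by an acid chloride through the N-acylpyridinium salt is dependable, warm toluene keeps the waxy alcohol dissolved, any partial shift of the double bond out of conjugation would be harmless because both positional isomers give the same dienolate in step 4, and no stereocentre is formed.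

Step 2
Reactants: 4 ethyl 2-hydroxypent-4-enoate (racemic)
Product: 5 ethyl 2-(tert-butyldimethylsilyloxy)pent-4-enoate (racemic)
Conditions: TBSCl (1.2 equiv), imidazole (2.5 equiv), DMF, 23 °C
Reagents that add atoms: tert-butyldimethylsilyl chloride (TBSCl), CC(C)(C)[Si](C)(C)Cl
Why: Imidazole-promoted silyl ether formation on an unhindered secondary α-hydroxy ester is routine, and it leaves the ester, the alkene and the racemic centre untouched.

Step 3
Reactants: 5 ethyl 2-(tert-butyldimethylsilyloxy)pent-4-enoate
Product: 7 2-(tert-butyldimethylsilyloxy)pent-4-enal (racemic), via aluminium hemiacetal 6 (not isolated)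
Conditions: iBu2AlH (1.1 equiv), CH2Cl2, −78 °C; then aq KNaC4H4O6 (potassium sodium tartrate), 23 °C
Reagents that add atoms: none
Why: In this partial ester reduction the tetrahedral adduct 6, stabilised by the electron-withdrawing α-silyloxy group, should persist at −78 °C and collapse only on aqueous quench, so hydride is delivered once and no new stereocentre remains in 7.

Step 4
Reactants: 3 tetracosyl (E)-but-2-enoate; 7 2-(tert-butyldimethylsilyloxy)pent-4-enal
Product: 10 tetracosyl 4-(tert-butyldimethylsilyloxy)-3-hydroxy-2-vinylhept-6-enoate (mixture of racemic diastereomers), via lithium dienolate 8 (not isolated), via lithium aldolate 9 (not isolated)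
Conditions: LiN(iPr)2 (1.15 equiv), THF–DMPU 5:1, −78 °C, 3 added dropwise as a dilute THF solution; then 7 (1.2 equiv), −78 °C; then AcOH in THF, −78 °C
Reagents that add atoms: none
Why: γ-Deprotonation of the crotonate in the presence of DMPU (which suppresses conjugate addition of the amide and self-Michael addition) gives the extended dienolate 8, which under kinetic control undergoes aldol addition at its α-carbon through a closed Zimmerman–Traxler transition state to aldolate 9; the cold acid quench forestalls retro-aldol drift to the γ-adduct and conjugation of the vinyl group (a silyl shift between the two vicinal oxygens would be harmless, since step 6 converges both isomers), and the two new centres arise with little control and are deliberately left as a mixture that step 7 flattens.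

Step 5
Reactants: 10 tetracosyl 4-(tert-butyldimethylsilyloxy)-3-hydroxy-2-vinylhept-6-enoate
Product: 11 tetracosyl 5-(tert-butyldimethylsilyloxy)-6-hydroxycyclohex-2-ene-1-carboxylate (mixture of racemic diastereomers)
Conditions: second-generation Grubbs catalyst RuCl2(=CHPh)(H2IMes)(PCy3) (3 mol %), 1,4-benzoquinone (10 mol %), CH2Cl2 (0.01 M), 40 °C, argon sparge
Reagents that add atoms: none
Why: After loss of PCy3 the ruthenium benzylidene exchanges onto the unhindered homoallylic vinyl group of 10, the resulting alkylidene adds [2+2] to the α-vinyl group of the same molecule to give a ruthenacyclobutane, and cycloreversion releases cyclohexene 11 and a ruthenium methylidene that re-enters the cycle with loss of ethylene. This is plain ring-closing olefin metathesis of an octa-1,7-diene with two monosubstituted termini, the substrate class on which this catalyst is most dependable, and a free secondary hydroxyl, an ester and a silyl ether are all tolerated. The one ring formed is the six-membered carbocycle, closed by joining the two internal alkene carbons as C5=C6 across the four-carbon sp3 tether C1–C2–C3–C4 while both terminal CH2 groups leave. No stereocentre is created and the three present are not touched; each diastereomer can place its substituents on a half-chair cyclohexene, so the whole mixture should close. The step needs cyclisation to win over acyclic diene oligomerisation and over migration of the α-vinyl double bond into conjugation with the ester: the first is secured by the 1,7-spacing of the alkenes (a strain-free six-membered ring is the only small ring open to them), by dilution and by escape of ethylene, the second by the speed of the closure and by 1,4-benzoquinone, which intercepts ruthenium hydrides.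

Step 6
Reactants: 11 tetracosyl 5-(tert-butyldimethylsilyloxy)-6-hydroxycyclohex-2-ene-1-carboxylate
Product: 12 tetracosyl 5,6-dihydroxycyclohex-2-ene-1-carboxylate (mixture of racemic diastereomers)
Conditions: HF·pyridine, extra pyridine, THF, 0 to 23 °C (polyethylene vessel)
Reagents that add atoms: none
Why: Fluoride-driven cleavage of a secondary silyl ether under buffered, weakly acidic conditions generates no alkoxide or naked fluoride base, so E1cB loss of the β-hydroxyl, retro-aldol ring opening, lactonisation onto the ester and double-bond migration should all be avoided and the stereocentres stay as they are.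

Step 7
Reactants: 12 tetracosyl 5,6-dihydroxycyclohex-2-ene-1-carboxylate
Product: 14 tetracosyl 2,3-dihydroxybenzoate (gentiside K), via diketone 13 (not isolated)
Conditions: IBX (2.2 equiv), DMSO–THF 1:2, 30 °C, under argon; then aq Na2S2O4, pH 6–7 phosphate buffer
Reagents that add atoms: none
Why: IBX oxidises vicinal diols to 1,2-diketones without C–C cleavage (each hydroxyl reacts through its own monodentate iodic ester, whereas Dess–Martin periodinane can chelate a free glycol and cleave it), and diketone 13, whose C1–H is flanked by ester, ketone and alkene and whose C4–H2 is flanked by ketone and alkene, should enolise twice to the aromatic catechol, which removes all three stereocentres; the oxidant is kept near two equivalents and the dithionite wash returns any over-oxidised material to the catechol level.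

## Compound list

1 | 1-tetracosanol | CCCCCCCCCCCCCCCCCCCCCCCCO | starting material
2 | (E)-but-2-enoyl chloride (crotonyl chloride) | C/C=C/C(=O)Cl | starting material
3 | tetracosyl (E)-but-2-enoate | CCCCCCCCCCCCCCCCCCCCCCCCOC(=O)/C=C/C | intermediate
4 | ethyl 2-hydroxypent-4-enoate (racemic) | CCOC(=O)C(O)CC=C | starting material
5 | ethyl 2-(tert-butyldimethylsilyloxy)pent-4-enoate (racemic) | CCOC(=O)C(CC=C)O[Si](C)(C)C(C)(C)C | intermediate
6 | diisobutylaluminium hemiacetal of 5 (not isolated) | CCOC(O[Al](CC(C)C)CC(C)C)C(CC=C)O[Si](C)(C)C(C)(C)C | intermediate
7 | 2-(tert-butyldimethylsilyloxy)pent-4-enal (racemic) | O=CC(CC=C)O[Si](C)(C)C(C)(C)C | intermediate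
8 | lithium dienolate of tetracosyl crotonate (not isolated) | CCCCCCCCCCCCCCCCCCCCCCCCOC([O-])=CC=C.[Li+] | intermediate
9 | lithium aldolate of 10 (not isolated, diastereomer mixture) | CCCCCCCCCCCCCCCCCCCCCCCCOC(=O)C(C=C)C([O-])C(CC=C)O[Si](C)(C)C(C)(C)C.[Li+] | intermediate
10 | tetracosyl 4-(tert-butyldimethylsilyloxy)-3-hydroxy-2-vinylhept-6-enoate (diastereomer mixture) | CCCCCCCCCCCCCCCCCCCCCCCCOC(=O)C(C=C)C(O)C(O[Si](C)(C)C(C)(C)C)CC=C | intermediate
11 | tetracosyl 5-(tert-butyldimethylsilyloxy)-6-hydroxycyclohex-2-ene-1-carboxylate (diastereomer mixture) | CCCCCCCCCCCCCCCCCCCCCCCCOC(=O)C1C=CCC(O[Si](C)(C)C(C)(C)C)C1O | intermediate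
12 | tetracosyl 5,6-dihydroxycyclohex-2-ene-1-carboxylate (diastereomer mixture) | CCCCCCCCCCCCCCCCCCCCCCCCOC(=O)C1C=CCC(O)C1O | intermediate
13 | tetracosyl 5,6-dioxocyclohex-2-ene-1-carboxylate (not isolated) | CCCCCCCCCCCCCCCCCCCCCCCCOC(=O)C1C=CCC(=O)C1=O | intermediate
14 | tetracosyl 2,3-dihydroxybenzoate (gentiside K, no stereocentre) | CCCCCCCCCCCCCCCCCCCCCCCCOC(=O)c1cccc(O)c1O | target

## Step count and risks

Total step count: 7.
Longest linear sequence: 6 steps (4 → 5 → 7 → 10 → 11 → 12 → 14, steps 2 to 7).

**Step 7 (double oxidation and aromatisation)**

- What may go wrong:
  - Water may be lost at the half-oxidised stage, so that the ring aromatises by dehydration instead of by the second oxidation and one ring oxygen is lost.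
  - Surplus pentavalent iodine may oxidise the freshly formed catechol further.
  - The lipid may separate from the DMSO-rich medium.
- Fallback, setting out from 11 and coming back at 14: the two oxidation events are separated, and the second is run as a dehydrogenation while the C3 oxygen is still silylated.
  - The only free hydroxyl of 11 is oxidised with Dess–Martin periodinane and NaHCO3 in CH2Cl2. The substrate is a mono-alcohol, so glycol cleavage cannot occur. The product is tetracosyl 5-(tert-butyldimethylsilyloxy)-6-oxocyclohex-2-ene-1-carboxylate F1, a β-keto ester that should sit largely as its conjugated dienol.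
  - DDQ in 1,4-dioxane at 23 °C then takes hydride from C4 (the cation is stabilised by the C2 oxygen) and a proton from C3. This should give tetracosyl 3-(tert-butyldimethylsilyloxy)-2-hydroxybenzoate F2, in which the catechol is masked from the oxidant.
  - TBAF buffered with AcOH in THF at 0 °C cleaves the aryl silyl ether to 14.

**Step 5 (ring-closing metathesis)**

- What may go wrong:
  - Ruthenium hydride species may move the α-vinyl double bond into conjugation with the ester before closure.
  - The alkylidene may be held back by chelation to the free hydroxyl or the ester carbonyl.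
  - Oligomerisation may compete.
- Fallback, setting out from 10 and coming back at 12: the substrate is reshaped before closure.
  - TBSOTf and 2,6-lutidine in CH2Cl2 silylate the free hydroxyl to give tetracosyl 3,4-bis(tert-butyldimethylsilyloxy)-2-vinylhept-6-enoate F3. This compound has no hydrogen-bond donor and no retro-aldol path, and its two bulky vicinal silyloxy groups should fold the chain toward closure.
  - The same ruthenium catalyst closes it to tetracosyl 5,6-bis(tert-butyldimethylsilyloxy)cyclohex-2-ene-1-carboxylate F4.
  - HF·pyridine in THF removes both silyl groups to reach 12.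

**Step 4 (dienolate aldol)**

- What may go wrong:
  - The waxy ester may crystallise from THF at −78 °C before it is deprotonated.
  - The dienolate may add in Michael fashion to unreacted crotonate.
  - The aldol may reverse and drift to the γ-adduct.
- Fallback, setting out from 3 and coming back at 10: the strong-base enolisation is replaced by a neutral allylmetal addition at room temperature.
  - Wohl–Ziegler bromination (NBS, AIBN, PhCF3, reflux) gives tetracosyl (E)-4-bromobut-2-enoate F5.
  - Indium metal in THF at 23 °C, with aldehyde 7 present (Barbier-type vinylogous Reformatsky reaction), inserts into the C–Br bond. The allylindium species is written in its simplest form as tetracosyl (E)-4-(dibromoindiganyl)but-2-enoate F6.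
  - F6 adds to the aldehyde with allylic transposition at the carbon α to the ester, giving the same α-vinyl β-hydroxy ester 10 at a temperature where the lipid stays dissolved.

## Further compounds

F1 | step 7 | tetracosyl 5-(tert-butyldimethylsilyloxy)-6-oxocyclohex-2-ene-1-carboxylate | CCCCCCCCCCCCCCCCCCCCCCCCOC(=O)C1C=CCC(O[Si](C)(C)C(C)(C)C)C1=O
F2 | step 7 | tetracosyl 3-(tert-butyldimethylsilyloxy)-2-hydroxybenzoate | CCCCCCCCCCCCCCCCCCCCCCCCOC(=O)c1cccc(O[Si](C)(C)C(C)(C)C)c1O
F3 | step 5 | tetracosyl 3,4-bis(tert-butyldimethylsilyloxy)-2-vinylhept-6-enoate | CCCCCCCCCCCCCCCCCCCCCCCCOC(=O)C(C=C)C(O[Si](C)(C)C(C)(C)C)C(O[Si](C)(C)C(C)(C)C)CC=C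
F4 | step 5 | tetracosyl 5,6-bis(tert-butyldimethylsilyloxy)cyclohex-2-ene-1-carboxylate | CCCCCCCCCCCCCCCCCCCCCCCCOC(=O)C1C=CCC(O[Si](C)(C)C(C)(C)C)C1O[Si](C)(C)C(C)(C)C
F5 | step 4 | tetracosyl (E)-4-bromobut-2-enoate | CCCCCCCCCCCCCCCCCCCCCCCCOC(=O)/C=C/CBr
F6 | step 4 | tetracosyl (E)-4-(dibromoindiganyl)but-2-enoate | CCCCCCCCCCCCCCCCCCCCCCCCOC(=O)/C=C/C[In](Br)Br
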